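**Plan**

- Retrosynthesis: the cinnamyl alcohol chain is cut back to a C5 nitrile and both CH2OH groups to vinyl groups. Each dihydrobenzofuran is then cut at O1–C7a and at C2–C3, the outer (cinnamyl) unit first and the inner unit second.
- Enabling feature: in both benzofuran rings the ether oxygen O1 sits on arene carbon C7a para to the carbon substituent at C5, and C3 is a benzylic CH with a one-carbon arm. A C5 nitrile therefore makes a C7a–F bond open to SNAr, and C3 can be the γ-carbon of an aryl-substituted allylboronate.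
- Forward: one allylboronate (9, from 5-bromovanillin) is used twice. Aldehyde plus 9 gives a homoallylic borate whose alkoxide closes the furan ring on C7a–F; reduction of the nitrile to CHO makes the next acceptor. The guaiacyl ring is bought, then the inner and then the outer dihydrobenzofuran arise.
- Stereochemistry: C2 of each unit comes from catalyst-controlled Re-face allylboration with (R)-TRIP. The E reagent gives anti adducts and hence 2,3-cis rings; both C3 centres are then relayed from C2 by equilibration to trans at the dialdehyde stage.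
- Endgame: nitrile to aldehyde, Wittig olefination, ester reduction, desilylation.

Key step: step 8

Remark: (R)-TRIP = (R)-3,3'-bis(2,4,6-triisopropylphenyl)-1,1'-binaphthyl-2,2'-diyl hydrogen phosphate; it is taken to steer the γ-aryl allylboronate to the Re face of an aryl aldehyde, the sense known for allyl- and (E)-crotyl-Bpin.

**Route**

Step 1
Reactants: 1 5-bromovanillin
Product: 3 3-bromo-4-hydroxy-5-methoxybenzonitrile, via aldoxime 2 (not isolated)
Conditions: NH2OH·HCl, DMSO, 100 °C
Reagents that add atoms: hydroxylamine hydrochloride, Cl.NO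
Why: Oximation followed by thermal dehydration of the aldoxime (one-pot aldehyde-to-nitrile conversion) should give the nitrile, which later activates the ring and is the masked side-chain carbon; no stereocentre is formed.

Step 2
Reactants: 3 3-bromo-4-hydroxy-5-methoxybenzonitrile
Product: 5 3-bromo-4-fluoro-5-methoxybenzonitrile, via aryl fluorosulfonate 4 (not isolated)
Conditions: SO2F2, NMe4F (anhydrous), DMF, rt to 60 °C
Reagents that add atoms: tetramethylammonium fluoride, C[N+](C)(C)C.[F-]
Why: Deoxyfluorination of a phenol through its aryl fluorosulfonate: the para-cyano group makes the ipso carbon electrophilic enough for fluoride to displace fluorosulfate by SNAr.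

Step 3
Reactants: 5 3-bromo-4-fluoro-5-methoxybenzonitrile; 6 (E)-3-(tert-butyldimethylsilyloxy)prop-1-enylboronic acid pinacol ester
Product: 8 (E)-4-fluoro-3-(3-hydroxyprop-1-en-1-yl)-5-methoxybenzonitrile, via allylic silyl ether 7 (not isolated)
Conditions: Pd(dppf)Cl2 (3 mol %), K3PO4, THF/H2O, 60 °C; then HCl (cat.), MeOH, rt
Reagents that add atoms: none
Why: Suzuki–Miyaura coupling of the aryl bromide with the (E)-alkenylboronate proceeds with retention of alkene geometry (the C–F bond is inert to palladium), and acid methanolysis then frees the allylic alcohol.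

Step 4
Reactants: 8 (E)-4-fluoro-3-(3-hydroxyprop-1-en-1-yl)-5-methoxybenzonitrile
Product: 9 (E)-4-fluoro-3-methoxy-5-[3-(4,4,5,5-tetramethyl-1,3,2-dioxaborolan-2-yl)prop-1-en-1-yl]benzonitrile
Conditions: B2pin2, [Pd(MeCN)4](BF4)2 (5 mol %), DMSO/MeOH, 40 °C
Reagents that add atoms: bis(pinacolato)diboron, CC1(C)OB(OC1(C)C)B1OC(C)(C)C(C)(C)O1
Why: Palladium-catalysed borylation of an allylic alcohol through an η3-allylpalladium intermediate should give the linear (E)-allylboronate, the conjugated regio- and stereoisomer.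

Step 5
Reactants: 10 vanillin
Product: 11 3-methoxy-4-(triisopropylsilyloxy)benzaldehyde
Conditions: TIPSCl, imidazole, DMF, rt
Reagents that add atoms: chlorotriisopropylsilane, CC(C)[Si](Cl)(C(C)C)C(C)C
Why: Imidazole-promoted silylation masks the only acidic group of the acceptor with a group that should tolerate tert-butoxide at low temperature, hydride reagents and osmium chemistry.

Step 6
Reactants: 11 3-methoxy-4-(triisopropylsilyloxy)benzaldehyde; 9 (E)-allylboronate
Product: 13 (2R,3S)-7-methoxy-2-[3-methoxy-4-(triisopropylsilyloxy)phenyl]-3-vinyl-2,3-dihydrobenzofuran-5-carbonitrile (2,3-cis), via homoallylic pinacol borate 12 (not isolated)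
Conditions: (R)-TRIP (5 mol %), 4 Å MS, toluene, 0 °C; then KOtBu, THF, −20 to 0 °C
Reagents that add atoms: none
Why: Chiral-phosphoric-acid-catalysed allylboration through a closed chair transition state (Re-face attack sets C2 as R, the E alkene gives the anti adduct), followed in the same flask by intramolecular SNAr of the freed alkoxide on the C–F bond para to the nitrile, should give the 2,3-cis dihydrobenzofuran as one enantiomer.

Step 7
Reactants: 13 cis-3-vinyl-dihydrobenzofuran-5-carbonitrile
Product: 15 (2R,3S)-7-methoxy-2-[3-methoxy-4-(triisopropylsilyloxy)phenyl]-3-vinyl-2,3-dihydrobenzofuran-5-carbaldehyde, via aldimine 14 (not isolated)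
Conditions: i-Bu2AlH (DIBAL-H), CH2Cl2, −78 °C; then aq. potassium sodium tartrate, dilute HCl, rt
Reagents that add atoms: water, O
Why: Partial reduction of the aryl nitrile by i-Bu2AlH stops at the imine stage, and hydrolysis gives the aldehyde; the vinyl group, the silyl ether and both stereocentres are untouched.

Step 8
Reactants: 15 dihydrobenzofuran-5-carbaldehyde; 9 (E)-allylboronate
Product: 17 (2R,3S)-7-methoxy-2-{(2R,3S)-7-methoxy-2-[3-methoxy-4-(triisopropylsilyloxy)phenyl]-3-vinyl-2,3-dihydrobenzofuran-5-yl}-3-vinyl-2,3-dihydrobenzofuran-5-carbonitrile (both rings 2,3-cis), via homoallylic pinacol borate 16 (not isolated)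
Conditions: (R)-TRIP (10 mol %), 4 Å MS, toluene, 0 °C to rt; then KOtBu, THF, −20 to 0 °C
Reagents that add atoms: none
Why: The chiral phosphoric acid activates the pinacol boronate by hydrogen bonding, so the γ-carbon of 9 adds to the Re face of the formyl group of 15 through a closed chair transition state with allyl transposition (C3–C2 bond) to give the anti borate 16; tert-butoxide then takes the boron, and the freed C2 alkoxide attacks C7a, para to the nitrile, and expels fluoride (O1–C7a bond). The closest known reaction types are the Brønsted-acid-catalysed asymmetric allyl- and crotylboration of aromatic aldehydes and the intramolecular SNAr etherification of a 4-fluorobenzonitrile, run here in one flask as a formal [3+2] annulation of the C=O group with a benzylic-carbanion/aryl-cation synthon. The furan ring closes by 5-exo-trig addition of oxygen to the arene, followed by loss of fluoride from the Meisenheimer anion. C2 (R) is set by the catalyst, to which the remote stereocentres of 15 should be indifferent; C3 follows from the E alkene geometry in the chair (anti adduct, hence the 2,3-cis ring) and is corrected to trans in step 9. The step needs chemoselectivity for CHO over the nitriles (which allylboronates respect), γ-selectivity (imposed by the six-membered transition state), and ring closure faster than attack of tert-butoxide on the fluoroarene (which intramolecularity and the prior capture of tert-butoxide by boron should secure); the vinyl group is a latent CH2OH that can neither retro-add, epimerise nor compete as a nucleophile.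

Step 9
Reactants: 17 bis-vinyl nitrile
Product: 20 (2R,3S)-3-(hydroxymethyl)-2-{(2R,3S)-3-(hydroxymethyl)-7-methoxy-2-[3-methoxy-4-(triisopropylsilyloxy)phenyl]-2,3-dihydrobenzofuran-5-yl}-7-methoxy-2,3-dihydrobenzofuran-5-carbonitrile (both rings 2,3-trans), via cis-dialdehyde 18 (not isolated), via trans-dialdehyde 19 (not isolated)
Conditions: OsO4 (cat.), NaIO4, 2,6-lutidine, dioxane/H2O, rt; extractive work-up; DBU (cat.), CH2Cl2, rt, argon; then MeOH, NaBH4, 0 °C
Reagents that add atoms: sodium periodate, [Na+].[O-]I(=O)(=O)=O; water, O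
Why: Lemieux–Johnson cleavage turns both vinyl groups into formyl groups, base-mediated enolisation equilibrates the two benzylic α-formyl C3 centres to the more stable 2,3-trans arrangement (thermodynamic relay from the fixed C2 centres; ring opening by β-elimination would be the reverse of a 5-endo-trig closure because the C2–O bond lies in the enolate plane), and NaBH4 then reduces both aldehydes while the nitrile survives.

Step 10
Reactants: 20 diol nitrile
Product: 22 (2R,3S)-3-(hydroxymethyl)-2-{(2R,3S)-3-(hydroxymethyl)-7-methoxy-2-[3-methoxy-4-(triisopropylsilyloxy)phenyl]-2,3-dihydrobenzofuran-5-yl}-7-methoxy-2,3-dihydrobenzofuran-5-carbaldehyde, via aldimine 21 (not isolated)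
Conditions: i-Bu2AlH (excess), CH2Cl2/THF, −78 to −20 °C; then aq. potassium sodium tartrate, dilute HCl
Reagents that add atoms: water, O
Why: As in step 7, i-Bu2AlH reduces the nitrile to the imine stage after deprotonating the two alcohols (hence the excess), and hydrolysis should give the aryl aldehyde.

Step 11
Reactants: 22 diol aldehyde
Product: 23 ethyl (E)-3-[(2R,3S)-3-(hydroxymethyl)-2-{(2R,3S)-3-(hydroxymethyl)-7-methoxy-2-[3-methoxy-4-(triisopropylsilyloxy)phenyl]-2,3-dihydrobenzofuran-5-yl}-7-methoxy-2,3-dihydrobenzofuran-5-yl]acrylate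
Conditions: Ph3P=CHCO2Et, toluene, 60 °C
Reagents that add atoms: ethyl (triphenylphosphoranylidene)acetate, CCOC(=O)C=P(c1ccccc1)(c1ccccc1)c1ccccc1
Why: Wittig olefination with a stabilised ylide is E-selective with aromatic aldehydes and tolerates free alcohols.

Step 12
Reactants: 23 cinnamate ester
Product: 24 (E)-3-[(2R,3S)-3-(hydroxymethyl)-2-{(2R,3S)-3-(hydroxymethyl)-7-methoxy-2-[3-methoxy-4-(triisopropylsilyloxy)phenyl]-2,3-dihydrobenzofuran-5-yl}-7-methoxy-2,3-dihydrobenzofuran-5-yl]prop-2-en-1-ol
Conditions: i-Bu2AlH (excess), CH2Cl2, −78 °C; aq. potassium sodium tartrate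
Reagents that add atoms: none
Why: 1,2-Reduction of the cinnamate ester by i-Bu2AlH at low temperature should give the (E)-allylic alcohol without touching the alkene or the aryl silyl ether.

Step 13
Reactants: 24 silyl-protected triol
Product: 25 (E)-3-[(2R,3S)-3-(hydroxymethyl)-2-{(2R,3S)-3-(hydroxymethyl)-2-(4-hydroxy-3-methoxyphenyl)-7-methoxy-2,3-dihydrobenzofuran-5-yl}-7-methoxy-2,3-dihydrobenzofuran-5-yl]prop-2-en-1-ol (CNP0250921.1)
Conditions: Bu4NF, AcOH, THF, 0 °C
Reagents that add atoms: none
Why: Fluoride-induced cleavage of the aryl silyl ether, buffered with acetic acid so that the phenoxide is protonated at once, should free the phenol while sparing the allylic alcohol and both benzylic aryl ethers.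

**Compound list**

1 | 5-bromovanillin (3-bromo-4-hydroxy-5-methoxybenzaldehyde) | COc1cc(C=O)cc(Br)c1O | starting material
2 | (E)-3-bromo-4-hydroxy-5-methoxybenzaldehyde oxime | COc1cc(/C=N/O)cc(Br)c1O | intermediate
3 | 3-bromo-4-hydroxy-5-methoxybenzonitrile | COc1cc(C#N)cc(Br)c1O | intermediate
4 | 2-bromo-4-cyano-6-methoxyphenyl fluorosulfonate | COc1cc(C#N)cc(Br)c1OS(=O)(=O)F | intermediate
5 | 3-bromo-4-fluoro-5-methoxybenzonitrile | COc1cc(C#N)cc(Br)c1F | intermediate
6 | (E)-3-(tert-butyldimethylsilyloxy)prop-1-enylboronic acid pinacol ester | CC(C)(C)[Si](C)(C)OC/C=C/B1OC(C)(C)C(C)(C)O1 | starting material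
7 | (E)-3-[3-(tert-butyldimethylsilyloxy)prop-1-en-1-yl]-4-fluoro-5-methoxybenzonitrile | COc1cc(C#N)cc(/C=C/CO[Si](C)(C)C(C)(C)C)c1F | intermediate
8 | (E)-4-fluoro-3-(3-hydroxyprop-1-en-1-yl)-5-methoxybenzonitrile | COc1cc(C#N)cc(/C=C/CO)c1F | intermediate
9 | (E)-4-fluoro-3-methoxy-5-[3-(4,4,5,5-tetramethyl-1,3,2-dioxaborolan-2-yl)prop-1-en-1-yl]benzonitrile | COc1cc(C#N)cc(/C=C/CB2OC(C)(C)C(C)(C)O2)c1F | intermediate
10 | vanillin | COc1cc(C=O)ccc1O | starting material
11 | 3-methoxy-4-(triisopropylsilyloxy)benzaldehyde | COc1cc(C=O)ccc1O[Si](C(C)C)(C(C)C)C(C)C | intermediate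
12 | pinacol borate of (1R,2S)-2-(5-cyano-2-fluoro-3-methoxyphenyl)-1-[3-methoxy-4-(triisopropylsilyloxy)phenyl]but-3-en-1-ol (anti) | COc1cc([C@H](OB2OC(C)(C)C(C)(C)O2)[C@@H](C=C)c2cc(C#N)cc(OC)c2F)ccc1O[Si](C(C)C)(C(C)C)C(C)C | intermediate
13 | (2R,3S)-7-methoxy-2-[3-methoxy-4-(triisopropylsilyloxy)phenyl]-3-vinyl-2,3-dihydrobenzofuran-5-carbonitrile (cis) | COc1cc([C@@H]2Oc3c(OC)cc(C#N)cc3[C@@H]2C=C)ccc1O[Si](C(C)C)(C(C)C)C(C)C | intermediate
14 | aldimine (C=NH) of 15, (2R,3S), cis | COc1cc([C@@H]2Oc3c(OC)cc(C=N)cc3[C@@H]2C=C)ccc1O[Si](C(C)C)(C(C)C)C(C)C | intermediate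
15 | (2R,3S)-7-methoxy-2-[3-methoxy-4-(triisopropylsilyloxy)phenyl]-3-vinyl-2,3-dihydrobenzofuran-5-carbaldehyde (cis) | COc1cc([C@@H]2Oc3c(OC)cc(C=O)cc3[C@@H]2C=C)ccc1O[Si](C(C)C)(C(C)C)C(C)C | intermediate
16 | pinacol borate of the (1R,2S) anti homoallylic alcohol from 15 and 9 (inner ring 2R,3S cis) | COc1cc([C@@H]2Oc3c(OC)cc([C@H](OB4OC(C)(C)C(C)(C)O4)[C@@H](C=C)c4cc(C#N)cc(OC)c4F)cc3[C@@H]2C=C)ccc1O[Si](C(C)C)(C(C)C)C(C)C | intermediate
17 | (2R,3S)-7-methoxy-2-{(2R,3S)-7-methoxy-2-[3-methoxy-4-(triisopropylsilyloxy)phenyl]-3-vinyl-2,3-dihydrobenzofuran-5-yl}-3-vinyl-2,3-dihydrobenzofuran-5-carbonitrile (cis,cis) | COc1cc([C@@H]2Oc3c(OC)cc([C@@H]4Oc5c(OC)cc(C#N)cc5[C@@H]4C=C)cc3[C@@H]2C=C)ccc1O[Si](C(C)C)(C(C)C)C(C)C | intermediate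
18 | cis,cis-dialdehyde (2R,3S in both rings): 3-formyl-2-(3-formyl-dihydrobenzofuranyl)-dihydrobenzofuran-5-carbonitrile | COc1cc([C@@H]2Oc3c(OC)cc([C@@H]4Oc5c(OC)cc(C#N)cc5[C@@H]4C=O)cc3[C@@H]2C=O)ccc1O[Si](C(C)C)(C(C)C)C(C)C | intermediate
19 | trans,trans-dialdehyde (2R,3R in both rings) | COc1cc([C@@H]2Oc3c(OC)cc([C@@H]4Oc5c(OC)cc(C#N)cc5[C@H]4C=O)cc3[C@H]2C=O)ccc1O[Si](C(C)C)(C(C)C)C(C)C | intermediate
20 | (2R,3S)-3-(hydroxymethyl)-2-{(2R,3S)-3-(hydroxymethyl)-7-methoxy-2-[3-methoxy-4-(triisopropylsilyloxy)phenyl]-2,3-dihydrobenzofuran-5-yl}-7-methoxy-2,3-dihydrobenzofuran-5-carbonitrile (trans,trans) | COc1cc([C@@H]2Oc3c(OC)cc([C@@H]4Oc5c(OC)cc(C#N)cc5[C@H]4CO)cc3[C@H]2CO)ccc1O[Si](C(C)C)(C(C)C)C(C)C | intermediate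
21 | aldimine (C=NH) of 22 | COc1cc([C@@H]2Oc3c(OC)cc([C@@H]4Oc5c(OC)cc(C=N)cc5[C@H]4CO)cc3[C@H]2CO)ccc1O[Si](C(C)C)(C(C)C)C(C)C | intermediate
22 | trans,trans-diol 5-carbaldehyde (2R,3S in both rings) | COc1cc([C@@H]2Oc3c(OC)cc([C@@H]4Oc5c(OC)cc(C=O)cc5[C@H]4CO)cc3[C@H]2CO)ccc1O[Si](C(C)C)(C(C)C)C(C)C | intermediate
23 | ethyl (E)-acrylate of the trans,trans-diol (2R,3S in both rings) | COc1cc([C@@H]2Oc3c(OC)cc([C@@H]4Oc5c(OC)cc(/C=C/C(=O)OCC)cc5[C@H]4CO)cc3[C@H]2CO)ccc1O[Si](C(C)C)(C(C)C)C(C)C | intermediate
24 | O-triisopropylsilyl ether of the target (2R,3S in both rings, E alkene) | COc1cc([C@@H]2Oc3c(OC)cc([C@@H]4Oc5c(OC)cc(/C=C/CO)cc5[C@H]4CO)cc3[C@H]2CO)ccc1O[Si](C(C)C)(C(C)C)C(C)C | intermediate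
25 | (E)-3-[(2R,3S)-3-(hydroxymethyl)-2-{(2R,3S)-3-(hydroxymethyl)-2-(4-hydroxy-3-methoxyphenyl)-7-methoxy-2,3-dihydrobenzofuran-5-yl}-7-methoxy-2,3-dihydrobenzofuran-5-yl]prop-2-en-1-ol | COc1cc([C@@H]2Oc3c(OC)cc([C@@H]4Oc5c(OC)cc(/C=C/CO)cc5[C@H]4CO)cc3[C@H]2CO)ccc1O | target

**Count and risks**

Total steps: 13. Longest linear sequence: 12 steps (steps 1–4 and 6–13, from 5-bromovanillin).

Steps most likely to fail:

1. Step 8 (the same event is used in step 6). The conjugated γ-aryl allylboronate is a weak nucleophile and the aldehyde is electron-rich, so uncatalysed background addition may erode facial control; tert-butoxide may also attack the fluoroarene before the alkoxide is released. The fallback splits the event and changes the allyl metal. It sets out from alcohol 8 and aldehyde 15 and comes back at 17. Alcohol 8 is converted (CBr4, PPh3, Appel reaction) into the allylic bromide (E)-3-(3-bromoprop-1-en-1-yl)-4-fluoro-5-methoxybenzonitrile F1. A catalytic asymmetric Nozaki–Hiyama–Kishi allylation of 15 with F1 (CrCl2 cat., Mn, Me3SiCl, Et3N, chiral carbazole bis(oxazoline) ligand, THF) should give, through the chair transition state of the γ-aryl allylchromium reagent, the anti trimethylsilyl ether F2. Methanolysis (citric acid, MeOH) gives the anti homoallylic alcohol F3. Ring closure with KN(SiMe3)2 in THF at 0 °C, with no competing oxygen nucleophile present, gives 17.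

2. Step 9. The equilibration at C3 may stay incomplete, the aldehydes may be lost by β-elimination or autoxidation while they are enolised, or the electron-rich rings may be over-oxidised during the cleavage. The fallback moves the epimerisation to the ester level, where it is a standard operation for this ring system. It sets out from the crude dialdehyde 18 and comes back at 20. Pinnick oxidation (NaClO2, NaH2PO4, 2-methyl-2-butene) gives the cis,cis-dicarboxylic acid F4. Me3SiCHN2 in MeOH/toluene gives the cis,cis-dimethyl ester F5. NaOMe in MeOH/THF at 0 °C (short contact, to keep the aryl silyl ether) equilibrates both C3 centres to the trans,trans-dimethyl ester F6. LiBH4 in THF reduces both esters, leaves the nitrile, and gives 20.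

3. Step 4. Ionisation of the electron-poor cinnamyl alcohol on the cationic palladium catalyst may be slow, and the allylboronate may be lost by protodeboronation or isomerisation on prolonged heating. The fallback changes the leaving group and the activation mode. It sets out from 8 and comes back at 9. Acetylation (Ac2O, pyridine) gives the allylic acetate (E)-3-(5-cyano-2-fluoro-3-methoxyphenyl)allyl acetate F7. Oxidative addition to zerovalent palladium (Pd2(dba)3, B2pin2, DMSO, 50 °C; Miyaura-type allylic borylation) then gives 9.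

**Further compounds**

F1 | step 8 | (E)-3-(3-bromoprop-1-en-1-yl)-4-fluoro-5-methoxybenzonitrile | COc1cc(C#N)cc(/C=C/CBr)c1F
F2 | step 8 | trimethylsilyl ether of the (1R,2S) anti homoallylic alcohol F3 | COc1cc([C@@H]2Oc3c(OC)cc([C@H](O[Si](C)(C)C)[C@@H](C=C)c4cc(C#N)cc(OC)c4F)cc3[C@@H]2C=C)ccc1O[Si](C(C)C)(C(C)C)C(C)C
F3 | step 8 | (1R,2S) anti homoallylic alcohol from 15 (free OH form of 16) | COc1cc([C@@H]2Oc3c(OC)cc([C@H](O)[C@@H](C=C)c4cc(C#N)cc(OC)c4F)cc3[C@@H]2C=C)ccc1O[Si](C(C)C)(C(C)C)C(C)C
F4 | step 9 | cis,cis-dicarboxylic acid (2R,3S in both rings) | COc1cc([C@@H]2Oc3c(OC)cc([C@@H]4Oc5c(OC)cc(C#N)cc5[C@@H]4C(=O)O)cc3[C@@H]2C(=O)O)ccc1O[Si](C(C)C)(C(C)C)C(C)C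
F5 | step 9 | cis,cis-dimethyl ester (2R,3S in both rings) | COc1cc([C@@H]2Oc3c(OC)cc([C@@H]4Oc5c(OC)cc(C#N)cc5[C@@H]4C(=O)OC)cc3[C@@H]2C(=O)OC)ccc1O[Si](C(C)C)(C(C)C)C(C)C
F6 | step 9 | trans,trans-dimethyl ester (2R,3R in both rings) | COc1cc([C@@H]2Oc3c(OC)cc([C@@H]4Oc5c(OC)cc(C#N)cc5[C@H]4C(=O)OC)cc3[C@H]2C(=O)OC)ccc1O[Si](C(C)C)(C(C)C)C(C)C
F7 | step 4 | (E)-3-(5-cyano-2-fluoro-3-methoxyphenyl)allyl acetate | COc1cc(C#N)cc(/C=C/COC(C)=O)c1F
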